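The pyran (C) ring is cut at C3–C4 and O1–C8a: C3 lies between the benzylic C4 and the carbinol C2, so it can be introduced as the acyl-anion carbon of 1,3-dithiane, and the A-ring carbon C8a is ortho to C4a, which carries C4, so a benzylic chloride/aryl fluoride pair serves as 1,3-dielectrophile. In one flask the dithiane is added to the B-ring aldehyde, benzylated at C3 by the A-ring chloride and ring-closed by alkoxide SNAr at C8a. Unmasking gives a racemic flavan-3-one, whose labile C2–H allows an asymmetric hydrogenation with dynamic kinetic resolution to set both stereocentres; double galloylation of the 3,5-diol and hydrogenolysis finish the route.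

Key step: step 5

Remark on the chemistry: compounds 11–15 are racemic by design; both stereocentres are set in step 7, where the catalyst antipode is assigned by analogy with 2-arylcycloalkanones and is to be chosen so that (2R,3R) results.

Step 1
Reactants: 1 2,4,6-trifluorobenzaldehyde; 2 benzyl alcohol
Product: 3 4-(benzyloxy)-2,6-difluorobenzaldehyde
Conditions: Cs2CO3, DMF, 0 °C → rt
Reagents that add atoms: none
Why: SNAr (addition–elimination) in which the formyl group activates the C–F bonds and, in a dipolar aprotic solvent with a non-chelating counter-ion, the para fluoride should be replaced preferentially, while one equivalent of alcohol and the deactivating new alkoxy group should stop the reaction at mono-substitution.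

Step 2
Reactants: 3 4-(benzyloxy)-2,6-difluorobenzaldehyde; 4 allyl alcohol
Product: 5 2-(allyloxy)-4-(benzyloxy)-6-fluorobenzaldehyde
Conditions: Cs2CO3, DMF, rt → 40 °C
Reagents that add atoms: none
Why: Second SNAr at one of the two equivalent ortho fluorides, after which the ring carries two donors, so that the last fluoride should survive when one equivalent of alcohol is used.

Step 3
Reactants: 5 2-(allyloxy)-4-(benzyloxy)-6-fluorobenzaldehyde
Product: 6 [2-(allyloxy)-4-(benzyloxy)-6-fluorophenyl]methanol
Conditions: NaBH4, MeOH–THF, 0 °C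
Reagents that add atoms: none
Why: Borohydride reduction of the aldehyde, to which the aryl fluoride and the allyl and benzyl ethers are inert.

Step 4
Reactants: 6 [2-(allyloxy)-4-(benzyloxy)-6-fluorophenyl]methanol
Product: 7 1-(allyloxy)-5-(benzyloxy)-2-(chloromethyl)-3-fluorobenzene
Conditions: PPh3, NCS, THF, −20 → 0 °C
Reagents that add atoms: N-chlorosuccinimide, ClN1C(=O)CCC1=O
Why: Appel-type chlorination through an alkoxyphosphonium chloride under neutral conditions, which avoids acid-promoted ionisation of the electron-rich benzylic system; the chloride should be used at once.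

Step 5
Reactants: 8 1,3-dithiane; 9 3,4-bis(benzyloxy)benzaldehyde; 7 1-(allyloxy)-5-(benzyloxy)-2-(chloromethyl)-3-fluorobenzene
Product: 14 rac-5-(allyloxy)-7-(benzyloxy)-2-[3,4-bis(benzyloxy)phenyl]spiro[chromane-3,2'-[1,3]dithiane], via 2-lithio-1,3-dithiane 10 (not isolated), via lithium alkoxide of the aldehyde adduct 11 (not isolated), via O,C-dilithio species 12 (not isolated), via C3-benzylated lithium alkoxide 13 (not isolated)
Conditions: n-BuLi, THF, −30 °C; 9, −78 °C; n-BuLi, −30 °C; 7, −78 → −20 °C; then KOt-Bu, 18-crown-6, 0 → 50 °C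
Reagents that add atoms: none
Why: Corey–Seebach umpolung run as an anion relay: 2-lithio-1,3-dithiane (the future C3) adds to aldehyde 9 (C2–C3), a second lithiation gives the O,C-dilithio species 12 whose soft carbanion is benzylated by chloride 7 in an SN2 step (C3–C4), and after Li→K exchange the C2 alkoxide of 13 displaces the ortho fluoride through a Meisenheimer adduct (O1–C8a). The closest known reaction types are the sequential functionalisation of 1,3-dithiane with two electrophiles and the intramolecular alkoxide SNAr on 3,5-dialkoxyfluoroarenes used to close chroman rings. The pyran ring closes in a 6-exo-trig addition–elimination at the ipso carbon, helped by the Thorpe–Ingold effect of the spiro dithiane at C3. The only stereocentre formed, C2, arises without control in the aldehyde addition and is deliberately left racemic, because it is corrected by the dynamic hydrogenation of step 7. The step needs C- over O-benzylation (in THF the lithium alkoxide is far less nucleophilic than the dithianyl carbanion, and n-BuLi is fully consumed before 7 is added, which spares the acidic Ar–H next to fluorine) and a single oxygen nucleophile in the closure (C3 is a dithioketal, so there is neither a C3 alkoxide nor an enolate that could give a five-membered ether), while fluoride is the only SNAr leaving group on the ring and THF instead of DMSO should keep the allyl ether from isomerising.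

Step 6
Reactants: 14 rac-5-(allyloxy)-7-(benzyloxy)-2-[3,4-bis(benzyloxy)phenyl]spiro[chromane-3,2'-[1,3]dithiane]
Product: 15 rac-5-(allyloxy)-7-(benzyloxy)-2-[3,4-bis(benzyloxy)phenyl]chroman-3-one
Conditions: MeI, CaCO3, MeCN–H2O (9:1), 45 °C
Reagents that add atoms: water, O
Why: Alkylative dithioacetal hydrolysis, in which S-methylation turns sulfur into a leaving group and water delivers the carbonyl oxygen under CaCO3 buffering, conditions that are non-oxidising toward the electron-rich arenes and leave allyl and benzyl ethers intact; C2 is racemic here, so its lability is of no consequence.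

Step 7
Reactants: 15 rac-5-(allyloxy)-7-(benzyloxy)-2-[3,4-bis(benzyloxy)phenyl]chroman-3-one
Product: 16 (2R,3R)-5-(allyloxy)-7-(benzyloxy)-2-[3,4-bis(benzyloxy)phenyl]chroman-3-ol
Conditions: H2 (50 atm), RuCl2[(R)-Xyl-SDP][(S,S)-DPEN] (cat., or its mirror image), KOt-Bu (cat.), i-PrOH–toluene, rt
Reagents that add atoms: none
Why: Noyori-type Ru(diphosphine)(diamine) asymmetric hydrogenation with dynamic kinetic resolution, in which C2–H (α to C=O, benzylic, α-aryloxy) should epimerise through the enolate faster than reduction, the catalyst reduces one ketone enantiomer preferentially with hydride delivery to the C3 face anti to the C2 aryl group (2,3-cis, as with 2-arylcycloalkanones), the catalyst antipode fixes (2R,3R), and the C=O-selective catalyst should leave the allyl C=C and the benzyl ethers untouched.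

Step 8
Reactants: 16 (2R,3R)-5-(allyloxy)-7-(benzyloxy)-2-[3,4-bis(benzyloxy)phenyl]chroman-3-ol
Product: 17 (2R,3R)-7-(benzyloxy)-2-[3,4-bis(benzyloxy)phenyl]chromane-3,5-diol
Conditions: Pd(PPh3)4 (cat.), morpholine, THF, rt
Reagents that add atoms: none
Why: Tsuji–Trost deallylation, in which Pd(0) ionises the aryl allyl ether to a π-allyl complex that morpholine captures, leaving benzyl ethers and both stereocentres untouched.

Step 9
Reactants: 17 (2R,3R)-7-(benzyloxy)-2-[3,4-bis(benzyloxy)phenyl]chromane-3,5-diol; 18 3,4,5-tris(benzyloxy)benzoic acid (first of the two equivalents that are incorporated)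
Product: 19 (2R,3R)-7-(benzyloxy)-2-[3,4-bis(benzyloxy)phenyl]chromane-3,5-diyl bis[3,4,5-tris(benzyloxy)benzoate]
Conditions: 18 (2.5 equiv in all), EDC·HCl (3 equiv), DMAP (0.5 equiv), CH2Cl2, 0 °C → rt
Reagents that add atoms: 3,4,5-tris(benzyloxy)benzoic acid (the second equivalent of 18), OC(=O)c1cc(OCc2ccccc2)c(OCc2ccccc2)c(OCc2ccccc2)c1
Why: Twofold Steglich esterification (carbodiimide activation, DMAP acyl transfer) in which one molecule of acid 18 acylates the phenolic 5-OH and a second molecule acylates the secondary 3-OH, the excess of acid and carbodiimide driving both to completion, with no bond to a stereocentre made or broken.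

Step 10
Reactants: 19 (2R,3R)-7-(benzyloxy)-2-[3,4-bis(benzyloxy)phenyl]chromane-3,5-diyl bis[3,4,5-tris(benzyloxy)benzoate]
Product: 20 epicatechin 3,5-di-O-gallate
Conditions: H2 (1 atm), Pd(OH)2/C, THF–EtOAc, rt
Reagents that add atoms: none
Why: Hydrogenolysis of all nine benzyl ethers over Pearlman's catalyst under neutral conditions in a non-nucleophilic solvent, so that the aryl and alkyl gallate esters should neither cleave nor migrate and C2/C3 stay as set.

Compound list
1 | 2,4,6-trifluorobenzaldehyde | O=Cc1c(F)cc(F)cc1F | starting material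
2 | benzyl alcohol | OCc1ccccc1 | starting material
3 | 4-(benzyloxy)-2,6-difluorobenzaldehyde | O=Cc1c(F)cc(OCc2ccccc2)cc1F | intermediate
4 | allyl alcohol | C=CCO | starting material
5 | 2-(allyloxy)-4-(benzyloxy)-6-fluorobenzaldehyde | O=Cc1c(F)cc(OCc2ccccc2)cc1OCC=C | intermediate
6 | [2-(allyloxy)-4-(benzyloxy)-6-fluorophenyl]methanol | OCc1c(F)cc(OCc2ccccc2)cc1OCC=C | intermediate
7 | 1-(allyloxy)-5-(benzyloxy)-2-(chloromethyl)-3-fluorobenzene | ClCc1c(F)cc(OCc2ccccc2)cc1OCC=C | intermediate
8 | 1,3-dithiane | C1CSCSC1 | starting material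
9 | 3,4-bis(benzyloxy)benzaldehyde | O=Cc1ccc(OCc2ccccc2)c(OCc2ccccc2)c1 | starting material
10 | 2-lithio-1,3-dithiane | [Li]C1SCCCS1 | intermediate (not isolated)
11 | rac-lithium [3,4-bis(benzyloxy)phenyl](1,3-dithian-2-yl)methoxide | [Li]OC(c1ccc(OCc2ccccc2)c(OCc2ccccc2)c1)C1SCCCS1 | intermediate (not isolated)
12 | rac-lithium [3,4-bis(benzyloxy)phenyl](2-lithio-1,3-dithian-2-yl)methoxide | [Li]OC(c1ccc(OCc2ccccc2)c(OCc2ccccc2)c1)C1([Li])SCCCS1 | intermediate (not isolated)
13 | rac-lithium [3,4-bis(benzyloxy)phenyl]{2-[2-(allyloxy)-4-(benzyloxy)-6-fluorobenzyl]-1,3-dithian-2-yl}methoxide | [Li]OC(c1ccc(OCc2ccccc2)c(OCc2ccccc2)c1)C1(Cc2c(F)cc(OCc3ccccc3)cc2OCC=C)SCCCS1 | intermediate (not isolated)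
14 | rac-5-(allyloxy)-7-(benzyloxy)-2-[3,4-bis(benzyloxy)phenyl]spiro[chromane-3,2'-[1,3]dithiane] | C=CCOc1cc(OCc2ccccc2)cc2c1CC1(SCCCS1)C(c1ccc(OCc3ccccc3)c(OCc3ccccc3)c1)O2 | intermediate
15 | rac-5-(allyloxy)-7-(benzyloxy)-2-[3,4-bis(benzyloxy)phenyl]chroman-3-one | C=CCOc1cc(OCc2ccccc2)cc2c1CC(=O)C(c1ccc(OCc3ccccc3)c(OCc3ccccc3)c1)O2 | intermediate
16 | (2R,3R)-5-(allyloxy)-7-(benzyloxy)-2-[3,4-bis(benzyloxy)phenyl]chroman-3-ol | C=CCOc1cc(OCc2ccccc2)cc2c1C[C@@H](O)[C@@H](c1ccc(OCc3ccccc3)c(OCc3ccccc3)c1)O2 | intermediate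
17 | (2R,3R)-7-(benzyloxy)-2-[3,4-bis(benzyloxy)phenyl]chromane-3,5-diol | Oc1cc(OCc2ccccc2)cc2c1C[C@@H](O)[C@@H](c1ccc(OCc3ccccc3)c(OCc3ccccc3)c1)O2 | intermediate
18 | 3,4,5-tris(benzyloxy)benzoic acid | OC(=O)c1cc(OCc2ccccc2)c(OCc2ccccc2)c(OCc2ccccc2)c1 | starting material
19 | (2R,3R)-7-(benzyloxy)-2-[3,4-bis(benzyloxy)phenyl]chromane-3,5-diyl bis[3,4,5-tris(benzyloxy)benzoate] | O=C(Oc1cc(OCc2ccccc2)cc2c1C[C@@H](OC(=O)c1cc(OCc3ccccc3)c(OCc3ccccc3)c(OCc3ccccc3)c1)[C@@H](c1ccc(OCc3ccccc3)c(OCc3ccccc3)c1)O2)c1cc(OCc2ccccc2)c(OCc2ccccc2)c(OCc2ccccc2)c1 | intermediate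
20 | epicatechin 3,5-di-O-gallate, (2R,3R) | O=C(Oc1cc(O)cc2c1C[C@@H](OC(=O)c1cc(O)c(O)c(O)c1)[C@@H](c1ccc(O)c(O)c1)O2)c1cc(O)c(O)c(O)c1 | target

Total step count: 10. Longest linear sequence: 10 steps (steps 1–10; compounds 8, 9 and 18 are commercial).

Steps most likely to fail

Step 5. The second lithiation of the oxido-substituted dithiane may be incomplete, the hindered carbanion may be protonated or transfer an electron instead of alkylating, and the potassium alkoxide may revert to aldehyde and dithianyl anion or isomerise the allyl ether before the SNAr closure is complete. The fallback gives up the one-flask relay for a stop-and-go sequence that sets out from 8 and 9 and comes back at 14. The adduct of 2-lithio-1,3-dithiane and 9 is quenched and purified as rac-[3,4-bis(benzyloxy)phenyl](1,3-dithian-2-yl)methanol F1. Its O,C-dianion (n-BuLi, 2 equiv, THF, −30 °C) is alkylated with 7 and protonated to give rac-[3,4-bis(benzyloxy)phenyl]{2-[2-(allyloxy)-4-(benzyloxy)-6-fluorobenzyl]-1,3-dithian-2-yl}methanol F2. This alcohol is closed separately as its naked potassium alkoxide (KH, DMF, 0 °C → rt) to 14, so that each bond formation can be optimised on purified material.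

Step 7. Discrimination between the equilibrating ketone enantiomers may be insufficient, the cis selectivity may erode, or the enolisable α-aryloxy ketone may condense or oxidise under the basic conditions. The fallback replaces catalytic dynamic resolution by substrate-controlled reduction and classical resolution; it sets out from 15 and comes back at 16. L-Selectride (THF, −78 °C) should attack anti to the C2 aryl group and give the cis racemate, that is 16 together with (2S,3S)-5-(allyloxy)-7-(benzyloxy)-2-[3,4-bis(benzyloxy)phenyl]chroman-3-ol F3. Acylation with (1S)-camphanic chloride (pyridine, DMAP) gives the diastereomeric esters (2R,3R)-5-(allyloxy)-7-(benzyloxy)-2-[3,4-bis(benzyloxy)phenyl]chroman-3-yl (1S)-camphanate F4 and (2S,3S)-5-(allyloxy)-7-(benzyloxy)-2-[3,4-bis(benzyloxy)phenyl]chroman-3-yl (1S)-camphanate F5, which are separated by chromatography or crystallisation. Methanolysis of F4 (K2CO3, MeOH) returns 16.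

Step 6. S-Methylation at the neopentyl-type spiro dithioketal may be sluggish, and the sensitive enolisable ketone may decompose (aldol condensation, air oxidation) during prolonged heating. The fallback activates sulfur by oxidation instead of alkylation; it sets out from 14 and comes back at 15. Sodium periodate (1 equiv, MeOH–THF–H2O, 0 °C) gives rac-5-(allyloxy)-7-(benzyloxy)-2-[3,4-bis(benzyloxy)phenyl]spiro[chromane-3,2'-[1,3]dithiane] 1'-oxide F6 (mixture of diastereomers). This S-oxide is hydrolysed at room temperature by dilute aqueous HCl in THF to 15.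

Further compounds
F1 | step 5 | rac-[3,4-bis(benzyloxy)phenyl](1,3-dithian-2-yl)methanol | OC(c1ccc(OCc2ccccc2)c(OCc2ccccc2)c1)C1SCCCS1
F2 | step 5 | rac-[3,4-bis(benzyloxy)phenyl]{2-[2-(allyloxy)-4-(benzyloxy)-6-fluorobenzyl]-1,3-dithian-2-yl}methanol | OC(c1ccc(OCc2ccccc2)c(OCc2ccccc2)c1)C1(Cc2c(F)cc(OCc3ccccc3)cc2OCC=C)SCCCS1
F3 | step 7 | (2S,3S)-5-(allyloxy)-7-(benzyloxy)-2-[3,4-bis(benzyloxy)phenyl]chroman-3-ol | C=CCOc1cc(OCc2ccccc2)cc2c1C[C@H](O)[C@H](c1ccc(OCc3ccccc3)c(OCc3ccccc3)c1)O2
F4 | step 7 | (2R,3R)-5-(allyloxy)-7-(benzyloxy)-2-[3,4-bis(benzyloxy)phenyl]chroman-3-yl (1S)-camphanate | C=CCOc1cc(OCc2ccccc2)cc2c1C[C@@H](OC(=O)[C@@]13CC[C@@](C)(C(=O)O1)C3(C)C)[C@@H](c1ccc(OCc3ccccc3)c(OCc3ccccc3)c1)O2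
F5 | step 7 | (2S,3S)-5-(allyloxy)-7-(benzyloxy)-2-[3,4-bis(benzyloxy)phenyl]chroman-3-yl (1S)-camphanate | C=CCOc1cc(OCc2ccccc2)cc2c1C[C@H](OC(=O)[C@@]13CC[C@@](C)(C(=O)O1)C3(C)C)[C@H](c1ccc(OCc3ccccc3)c(OCc3ccccc3)c1)O2
F6 | step 6 | rac-5-(allyloxy)-7-(benzyloxy)-2-[3,4-bis(benzyloxy)phenyl]spiro[chromane-3,2'-[1,3]dithiane] 1'-oxide | C=CCOc1cc(OCc2ccccc2)cc2c1CC1(SCCCS1=O)C(c1ccc(OCc3ccccc3)c(OCc3ccccc3)c1)O2
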